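**Strategy.** Everything rests on cutting the C3–C4 bond of the C4-unsubstituted chroman. Its C4 methylene lies ortho to the ring oxygen O1 on benzo ring A, the retron of an ortho-quinone methide, and C3 is alpha to C2 at the aldehyde level. One amine-catalysed [4+2] annulation therefore joins an arylacetaldehyde, which already holds the 3,4-trans-diaryl chroman and the central ring, to a transient ortho-quinone methide: in one operation it makes the C3–C4 bond, completes the pyran ring and sets C3. The precursor pair is an aldehyde and a 2-(sulfonylmethyl)phenol. The same annulation builds the first chroman earlier; four benzyl ethers fall in the last step.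

Key step: step 16

Remark: chroman atoms are numbered O1, C2, C3, C4 and the fused benzene ring is ring A; lactols 17 and 26 are carried as C2 anomer mixtures, 14 as an E/Z mixture and 7 to 9 as racemates, none of which affects the final stereochemistry.

Step 1
Reactants: 1 5-bromobenzene-1,3-diol
Product: 3 2-bromo-4,6-dihydroxybenzaldehyde, via iminium chloride 2 (not isolated)
Conditions: POCl3 (1.2 equiv), DMF, MeCN, −15 °C to rt; then H2O, 50 °C
Reagents that add atoms: N,N-dimethylformamide CN(C)C=O (formyl carbon); water O (formyl oxygen)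
Why: Vilsmeier–Haack formylation of a resorcinol attacks the carbon ortho to one hydroxyl and para to the other, and the C5 bromine makes the two such carbons equivalent, so one aldehyde should result.

Step 2
Reactants: 3 2-bromo-4,6-dihydroxybenzaldehyde
Product: 4 4-(benzyloxy)-2-bromo-6-hydroxybenzaldehyde
Conditions: BnBr (1.05 equiv), CsHCO3 (1.5 equiv), MeCN, 80 °C
Reagents that add atoms: benzyl bromide BrCc1ccccc1
Why: Williamson etherification should go at the hydroxyl para to the formyl group, which is the more acidic and free, whereas the ortho hydroxyl is held in a hydrogen bond to the carbonyl.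

Step 3
Reactants: 4 4-(benzyloxy)-2-bromo-6-hydroxybenzaldehyde
Product: 5 4-(benzyloxy)-2-bromo-6-methoxybenzaldehyde
Conditions: MeI (2 equiv), K2CO3, DMF, 40 °C
Reagents that add atoms: iodomethane CI
Why: Williamson methylation of the remaining chelated phenol under more forcing conditions fixes the methoxy group ortho and the benzyloxy group para to the formyl carbon, the future C4 of the first chroman.

Step 4
Reactants: 5 4-(benzyloxy)-2-bromo-6-methoxybenzaldehyde; 6 3-(benzyloxy)phenol
Product: 7 rac-7-(benzyloxy)-4-[4-(benzyloxy)-2-bromo-6-methoxyphenyl]-2-phenyl-4H-1,3,2-benzodioxaborinine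
Conditions: PhB(OH)2 (1.2 equiv), EtCO2H (0.3 equiv), toluene, reflux, Dean–Stark
Reagents that add atoms: phenylboronic acid OB(O)c1ccccc1
Why: Boronic acid-templated ortho-specific hydroxyalkylation of a phenol: the mixed boronate delivers the aldehyde only to a carbon ortho to the phenol oxygen, and the less hindered ortho carbon (para to the benzyloxy group) should react, fixing the C4–C4a bond of the first chroman.

Step 5
Reactants: 7 benzodioxaborinine
Product: 9 rac-5-(benzyloxy)-2-{[4-(benzyloxy)-2-bromo-6-methoxyphenyl](4-methylbenzenesulfonyl)methyl}phenol, via benzhydrol 8 (not isolated)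
Conditions: TolSO2Na (3 equiv), HCO2H/H2O/THF, rt
Reagents that add atoms: sodium 4-methylbenzenesulfinate Cc1ccc(cc1)S(=O)[O-].[Na+]
Why: Aqueous acid hydrolyses the cyclic boronate to the ortho-hydroxybenzhydrol, whose benzylic C–O bond ionises readily between two donor-substituted rings and is captured at sulfur by sulfinate (SN1 substitution), giving a bench-stable quinone methide precursor.

Step 6
Reactants: 10 2,6-dimethoxyphenol
Product: 11 2-(benzyloxy)-1,3-dimethoxybenzene
Conditions: BnBr (1.2 equiv), K2CO3, DMF, 60 °C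
Reagents that add atoms: benzyl bromide BrCc1ccccc1
Why: Williamson benzylation of the hindered phenol.

Step 7
Reactants: 11 2-(benzyloxy)-1,3-dimethoxybenzene
Product: 13 3-(benzyloxy)-2,4-dimethoxybenzaldehyde, via iminium chloride 12 (not isolated)
Conditions: POCl3 (1.5 equiv), DMF, 80 °C; then H2O, 60 °C
Reagents that add atoms: N,N-dimethylformamide CN(C)C=O (formyl carbon); water O (formyl oxygen)
Why: Vilsmeier–Haack formylation of a 1,2,3-trialkoxybenzene occurs at C4, ortho to one methoxy group and para to the other, as with 1,2,3-trimethoxybenzene.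

Step 8
Reactants: 13 3-(benzyloxy)-2,4-dimethoxybenzaldehyde
Product: 14 2-(benzyloxy)-1,3-dimethoxy-4-(2-methoxyethenyl)benzene (E/Z mixture)
Conditions: MeOCH2PPh3Cl (1.5 equiv), KOtBu, THF, 0 °C to rt
Reagents that add atoms: (methoxymethyl)triphenylphosphonium chloride COC[P+](c1ccccc1)(c1ccccc1)c1ccccc1.[Cl-]
Why: Wittig olefination with the methoxymethylene ylide gives the enol ether, both isomers of which hydrolyse to the same aldehyde.

Step 9
Reactants: 14 enol ether
Product: 15 2-[3-(benzyloxy)-2,4-dimethoxyphenyl]acetaldehyde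
Conditions: 2 M aq. HCl, THF, 50 °C
Reagents that add atoms: water O
Why: Acid hydrolysis of the enol ether (protonation at the benzylic carbon, hydration, loss of methanol) gives the one-carbon-homologated arylacetaldehyde.

Step 10
Reactants: 9 sulfone; 15 2-[3-(benzyloxy)-2,4-dimethoxyphenyl]acetaldehyde (1.5 equiv)
Product: 17 (3R,4S)-7-(benzyloxy)-4-[4-(benzyloxy)-2-bromo-6-methoxyphenyl]-3-[3-(benzyloxy)-2,4-dimethoxyphenyl]chroman-2-ol, via ortho-quinone methide 16 (not isolated)
Conditions: (R)-2-[diphenyl(trimethylsilyloxy)methyl]pyrrolidine (20 mol %), Na2CO3 (1 M aq., 2 equiv), toluene, 0 °C to rt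
Reagents that add atoms: none
Why: Aminocatalytic formal inverse-electron-demand oxa-Diels–Alder reaction: carbonate eliminates sulfinate to give the quinone methide, the (E)-enamine of 15 adds through the face left open by the (R)-catalyst in a synclinal Michael transition state and the phenoxide closes onto the iminium carbon, so C3 (R) and C4 (S) should be set together as the 3,4-trans pair before hydrolysis releases the lactol.

Step 11
Reactants: 17 lactol
Product: 18 (3R,4S)-7-(benzyloxy)-4-[4-(benzyloxy)-2-bromo-6-methoxyphenyl]-3-[3-(benzyloxy)-2,4-dimethoxyphenyl]chromane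
Conditions: Et3SiH (3 equiv), BF3·OEt2 (2 equiv), CH2Cl2, −78 to −20 °C
Reagents that add atoms: none
Why: Ionic hydrogenation: BF3 ionises the anomeric hydroxyl to a cyclic oxocarbenium ion that the silane reduces to CH2, leaving C3 and C4 (already in the more stable trans arrangement) untouched.

Step 12
Reactants: 18 aryl bromide
Product: 19 (3R,4S)-4-[2-allyl-4-(benzyloxy)-6-methoxyphenyl]-7-(benzyloxy)-3-[3-(benzyloxy)-2,4-dimethoxyphenyl]chromane
Conditions: allylSnBu3 (1.5 equiv), Pd(P(t-Bu)3)2 (5 mol %), CsF (2.2 equiv), dioxane, 90 °C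
Reagents that add atoms: allyltributylstannane C=CC[Sn](CCCC)(CCCC)CCCC
Why: Migita–Kosugi–Stille coupling; the bulky electron-rich phosphine serves the hindered, electron-rich aryl bromide and fluoride activates the stannane.

Step 13
Reactants: 19 allyl arene
Product: 21 2-{5-(benzyloxy)-2-[(3R,4S)-7-(benzyloxy)-3-[3-(benzyloxy)-2,4-dimethoxyphenyl]chroman-4-yl]-3-methoxyphenyl}acetaldehyde, via diol 20 (not isolated)
Conditions: OsO4 (2 mol %), NaIO4 (4 equiv), 2,6-lutidine (2 equiv), dioxane/H2O, rt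
Reagents that add atoms: osmium tetroxide O=[Os](=O)(=O)=O (delivers the oxygen); sodium periodate [Na+].[O-]I(=O)(=O)=O (replenishes it)
Why: Lemieux–Johnson oxidation: the only alkene is dihydroxylated and the diol cleaved to the arylacetaldehyde, with lutidine suppressing over-oxidation; the aldehyde is used crude.

Step 14
Reactants: 22 4-(benzyloxy)-2-hydroxybenzaldehyde
Product: 23 5-(benzyloxy)-2-(hydroxymethyl)phenol
Conditions: NaBH4, MeOH, 0 °C
Reagents that add atoms: none
Why: Borohydride reduction of the aldehyde to the salicyl alcohol, the phenol needing no protection.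

Step 15
Reactants: 23 5-(benzyloxy)-2-(hydroxymethyl)phenol
Product: 24 5-(benzyloxy)-2-[(4-methylbenzenesulfonyl)methyl]phenol
Conditions: TolSO2Na (3 equiv), HCO2H/H2O, rt
Reagents that add atoms: sodium 4-methylbenzenesulfinate Cc1ccc(cc1)S(=O)[O-].[Na+]
Why: Acid-promoted SN1 substitution of the para-alkoxy-stabilised ortho-hydroxybenzyl cation by sulfinate at sulfur, used in excess so that it outruns self-condensation of the electron-rich ring.

Step 16
Reactants: 21 arylacetaldehyde; 24 5-(benzyloxy)-2-[(4-methylbenzenesulfonyl)methyl]phenol (1.3 equiv)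
Product: 26 (3R)-7-(benzyloxy)-3-{5-(benzyloxy)-2-[(3R,4S)-7-(benzyloxy)-3-[3-(benzyloxy)-2,4-dimethoxyphenyl]chroman-4-yl]-3-methoxyphenyl}chroman-2-ol, via ortho-quinone methide 25 (not isolated)
Conditions: (R)-2-[diphenyl(trimethylsilyloxy)methyl]pyrrolidine (20 mol %), Na2CO3 (1 M aq., 2 equiv), toluene, 0 °C
Reagents that add atoms: none
Why: Carbonate eliminates sulfinate from 24 to give the push-pull ortho-quinone methide 25 while the catalyst turns 21 into its (E)-enamine; the enamine carbon (future C3) attacks the exocyclic CH2 (future C4), the phenoxide oxygen O1 closes onto the iminium carbon C2, and water then releases the lactol and the catalyst. The closest known reaction type is the aminocatalytic formal inverse-electron-demand oxa-Diels–Alder reaction (Michael addition then hemiaminalisation) of aldehydes with ortho-quinone methides generated from 2-(sulfonylmethyl)phenols. The pyran ring of the second chroman is closed as a [4+2] annulation in which C3–C4 is the stereodefining bond and O1–C2 follows as a 6-exo-trig closure. The single new centre C3 (R) is controlled by the catalyst: the diphenyl(silyloxy)methyl arm of the (R)-pyrrolidine blocks one enamine face, so the unhindered CH2 terminus should add to the other (Re) face whatever the remote C3 and C4 centres of the first chroman prefer. The step needs enamine C-alkylation to outrun a racemic carbonate-mediated enolate addition and needs the new alpha-aryl centre to stay configurationally stable; the biphasic weak base, the low temperature and the closed lactol form of the product (little free aldehyde) should secure this, and 26 is reduced at once in step 17.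

Step 17
Reactants: 26 lactol
Product: 27 (3R,4S)-7-(benzyloxy)-4-{4-(benzyloxy)-2-[(3R)-7-(benzyloxy)chroman-3-yl]-6-methoxyphenyl}-3-[3-(benzyloxy)-2,4-dimethoxyphenyl]chromane
Conditions: Et3SiH (5 equiv), BF3·OEt2 (2 equiv), CH2Cl2, −78 °C
Reagents that add atoms: none
Why: Ionic hydrogenation as in step 11, run cold with excess silane so that hydride capture of the oxocarbenium ion outruns loss of the C3 proton.

Step 18
Reactants: 27 tetrabenzyl ether
Product: 28 (3R,4S)-4-{4-hydroxy-2-[(3R)-7-hydroxychroman-3-yl]-6-methoxyphenyl}-3-(3-hydroxy-2,4-dimethoxyphenyl)chroman-7-ol (CNP0305801.1)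
Conditions: H2 (1 atm), 10% Pd/C, EtOAc/MeOH, rt
Reagents that add atoms: none
Why: Hydrogenolysis of the four benzyl aryl ethers over palladium; no other bond is cleavable, since C4 of the first chroman carries only carbon and hydrogen and the ring C–O bonds are not benzylic.

**Compound list**

1 | 5-bromobenzene-1,3-diol | Oc1cc(O)cc(Br)c1 | starting material
2 | [(2-bromo-4,6-dihydroxyphenyl)methylidene]dimethyliminium chloride (not isolated) | C[N+](C)=Cc1c(O)cc(O)cc1Br.[Cl-] | intermediate
3 | 2-bromo-4,6-dihydroxybenzaldehyde | O=Cc1c(O)cc(O)cc1Br | intermediate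
4 | 4-(benzyloxy)-2-bromo-6-hydroxybenzaldehyde | O=Cc1c(O)cc(OCc2ccccc2)cc1Br | intermediate
5 | 4-(benzyloxy)-2-bromo-6-methoxybenzaldehyde | COc1cc(OCc2ccccc2)cc(Br)c1C=O | intermediate
6 | 3-(benzyloxy)phenol | Oc1cccc(OCc2ccccc2)c1 | starting material
7 | rac-7-(benzyloxy)-4-[4-(benzyloxy)-2-bromo-6-methoxyphenyl]-2-phenyl-4H-1,3,2-benzodioxaborinine | COc1cc(OCc2ccccc2)cc(Br)c1C1OB(c2ccccc2)Oc2cc(OCc3ccccc3)ccc21 | intermediate
8 | rac-5-(benzyloxy)-2-{[4-(benzyloxy)-2-bromo-6-methoxyphenyl](hydroxy)methyl}phenol (not isolated) | COc1cc(OCc2ccccc2)cc(Br)c1C(O)c1ccc(OCc2ccccc2)cc1O | intermediate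
9 | rac-5-(benzyloxy)-2-{[4-(benzyloxy)-2-bromo-6-methoxyphenyl](4-methylbenzenesulfonyl)methyl}phenol | COc1cc(OCc2ccccc2)cc(Br)c1C(c1ccc(OCc2ccccc2)cc1O)S(=O)(=O)c1ccc(C)cc1 | intermediate
10 | 2,6-dimethoxyphenol | COc1cccc(OC)c1O | starting material
11 | 2-(benzyloxy)-1,3-dimethoxybenzene | COc1cccc(OC)c1OCc1ccccc1 | intermediate
12 | {[3-(benzyloxy)-2,4-dimethoxyphenyl]methylidene}dimethyliminium chloride (not isolated) | COc1ccc(C=[N+](C)C)c(OC)c1OCc1ccccc1.[Cl-] | intermediate
13 | 3-(benzyloxy)-2,4-dimethoxybenzaldehyde | COc1ccc(C=O)c(OC)c1OCc1ccccc1 | intermediate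
14 | 2-(benzyloxy)-1,3-dimethoxy-4-(2-methoxyethenyl)benzene (E/Z mixture) | COC=Cc1ccc(OC)c(OCc2ccccc2)c1OC | intermediate
15 | 2-[3-(benzyloxy)-2,4-dimethoxyphenyl]acetaldehyde | COc1ccc(CC=O)c(OC)c1OCc1ccccc1 | intermediate
16 | 3-(benzyloxy)-6-{[4-(benzyloxy)-2-bromo-6-methoxyphenyl]methylidene}cyclohexa-2,4-dien-1-one (not isolated) | COc1cc(OCc2ccccc2)cc(Br)c1C=C1C=CC(OCc2ccccc2)=CC1=O | intermediate
17 | (3R,4S)-7-(benzyloxy)-4-[4-(benzyloxy)-2-bromo-6-methoxyphenyl]-3-[3-(benzyloxy)-2,4-dimethoxyphenyl]chroman-2-ol (C2 anomers) | COc1ccc([C@@H]2C(O)Oc3cc(OCc4ccccc4)ccc3[C@H]2c2c(OC)cc(OCc3ccccc3)cc2Br)c(OC)c1OCc1ccccc1 | intermediate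
18 | (3R,4S)-7-(benzyloxy)-4-[4-(benzyloxy)-2-bromo-6-methoxyphenyl]-3-[3-(benzyloxy)-2,4-dimethoxyphenyl]chromane | COc1ccc([C@@H]2COc3cc(OCc4ccccc4)ccc3[C@H]2c2c(OC)cc(OCc3ccccc3)cc2Br)c(OC)c1OCc1ccccc1 | intermediate
19 | (3R,4S)-4-[2-allyl-4-(benzyloxy)-6-methoxyphenyl]-7-(benzyloxy)-3-[3-(benzyloxy)-2,4-dimethoxyphenyl]chromane | COc1ccc([C@@H]2COc3cc(OCc4ccccc4)ccc3[C@H]2c2c(OC)cc(OCc3ccccc3)cc2CC=C)c(OC)c1OCc1ccccc1 | intermediate
20 | 3-{5-(benzyloxy)-2-[(3R,4S)-7-(benzyloxy)-3-[3-(benzyloxy)-2,4-dimethoxyphenyl]chroman-4-yl]-3-methoxyphenyl}propane-1,2-diol (carbinol epimers; not isolated) | COc1ccc([C@@H]2COc3cc(OCc4ccccc4)ccc3[C@H]2c2c(OC)cc(OCc3ccccc3)cc2CC(O)CO)c(OC)c1OCc1ccccc1 | intermediate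
21 | 2-{5-(benzyloxy)-2-[(3R,4S)-7-(benzyloxy)-3-[3-(benzyloxy)-2,4-dimethoxyphenyl]chroman-4-yl]-3-methoxyphenyl}acetaldehyde | COc1ccc([C@@H]2COc3cc(OCc4ccccc4)ccc3[C@H]2c2c(OC)cc(OCc3ccccc3)cc2CC=O)c(OC)c1OCc1ccccc1 | intermediate
22 | 4-(benzyloxy)-2-hydroxybenzaldehyde | O=Cc1ccc(OCc2ccccc2)cc1O | starting material
23 | 5-(benzyloxy)-2-(hydroxymethyl)phenol | OCc1ccc(OCc2ccccc2)cc1O | intermediate
24 | 5-(benzyloxy)-2-[(4-methylbenzenesulfonyl)methyl]phenol | Cc1ccc(cc1)S(=O)(=O)Cc1ccc(OCc2ccccc2)cc1O | intermediate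
25 | 3-(benzyloxy)-6-methylidenecyclohexa-2,4-dien-1-one (not isolated) | C=C1C=CC(OCc2ccccc2)=CC1=O | intermediate
26 | (3R)-7-(benzyloxy)-3-{5-(benzyloxy)-2-[(3R,4S)-7-(benzyloxy)-3-[3-(benzyloxy)-2,4-dimethoxyphenyl]chroman-4-yl]-3-methoxyphenyl}chroman-2-ol (C2 anomers) | COc1ccc([C@@H]2COc3cc(OCc4ccccc4)ccc3[C@H]2c2c(OC)cc(OCc3ccccc3)cc2[C@@H]2C(O)Oc3cc(OCc4ccccc4)ccc3C2)c(OC)c1OCc1ccccc1 | intermediate
27 | (3R,4S)-7-(benzyloxy)-4-{4-(benzyloxy)-2-[(3R)-7-(benzyloxy)chroman-3-yl]-6-methoxyphenyl}-3-[3-(benzyloxy)-2,4-dimethoxyphenyl]chromane | COc1ccc([C@@H]2COc3cc(OCc4ccccc4)ccc3[C@H]2c2c(OC)cc(OCc3ccccc3)cc2[C@@H]2COc3cc(OCc4ccccc4)ccc3C2)c(OC)c1OCc1ccccc1 | intermediate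
28 | (3R,4S)-4-{4-hydroxy-2-[(3R)-7-hydroxychroman-3-yl]-6-methoxyphenyl}-3-(3-hydroxy-2,4-dimethoxyphenyl)chroman-7-ol (CNP0305801.1) | COc1ccc([C@@H]2COc3cc(O)ccc3[C@H]2c2c(OC)cc(O)cc2[C@@H]2COc3cc(O)ccc3C2)c(OC)c1O | target

**Step count.** 18 steps in total; the longest linear sequence is 12 steps (1, 2, 3, 4, 5, 10, 11, 12, 13, 16, 17, 18).

**Steps most likely to fail**

1. Step 16 (key step). The new alpha-aryl centre may lose its configuration through enamine or enol tautomerisation of the open aldehyde form, a racemic base-mediated enolate addition may compete with the catalysed pathway, or the arylacetaldehyde may self-condense before it meets the short-lived quinone methide. The fallback sets out from 18 and comes back at 27. Stille coupling of 18 with 2-(tributylstannyl)prop-2-en-1-ol (Pd(PPh3)4, toluene, 110 °C) would give the 2-arylallyl alcohol F1. Mitsunobu etherification (PPh3, DIAD, THF) with 5-(benzyloxy)-2-ethenylphenol F2, itself made from 22 by Wittig methylenation (Ph3PCH3Br, KOtBu), would give the diene F3. Ring-closing metathesis (second-generation Grubbs catalyst RuCl2(H2IMes)(PCy3)(=CHPh), CH2Cl2, 40 °C) would close the same pyran ring through a C3=C4 double bond and give the isoflav-3-ene F4. Asymmetric hydrogenation with an iridium phosphino-oxazoline complex [Ir(cod)(L)]BArF (H2, 50 bar, CH2Cl2), the ligand enantiomer being chosen to deliver the 3R centre, would then give 27.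

2. Step 10. Addition to a methide carbon flanked by a 2,6-disubstituted aryl ring may be so slow that quinone methide oligomerisation and aldehyde self-condensation take over, or the trans selectivity may be poor. The fallback sets out from 9 and the E isomer of 14 and comes back at 18. A thermal inverse-electron-demand hetero-Diels–Alder reaction of quinone methide 16 (from 9 with K2CO3, toluene, 60 °C) with the neutral enol ether (E)-14 would give the racemic 3,4-trans 2-methoxychromane F5. Reduction of the acetal with Et3SiH/BF3·OEt2 would give the racemic chromane F6, and preparative chromatography on a chiral stationary phase would deliver 18.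

3. Step 17. The oxocarbenium ion may lose the C3 proton faster than it takes up hydride, and unselective reprotonation of the resulting 4H-chromene would erode the C3 configuration. The fallback sets out from 26 and comes back at 27. NaBH4 (MeOH/THF, 0 °C) would reduce the open aldehyde form of 26 to the ring-opened phenol alcohol F7 without any cationic intermediate, and Mitsunobu cyclisation (PPh3, DIAD, THF) would re-form the O1–C2 bond and give 27.

**Further compounds**

F1 | step 16 | 2-{5-(benzyloxy)-2-[(3R,4S)-7-(benzyloxy)-3-[3-(benzyloxy)-2,4-dimethoxyphenyl]chroman-4-yl]-3-methoxyphenyl}prop-2-en-1-ol | COc1ccc([C@@H]2COc3cc(OCc4ccccc4)ccc3[C@H]2c2c(OC)cc(OCc3ccccc3)cc2C(=C)CO)c(OC)c1OCc1ccccc1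
F2 | step 16 | 5-(benzyloxy)-2-ethenylphenol | C=Cc1ccc(OCc2ccccc2)cc1O
F3 | step 16 | (3R,4S)-7-(benzyloxy)-4-[4-(benzyloxy)-2-(3-{[5-(benzyloxy)-2-ethenylphenyl]oxy}prop-1-en-2-yl)-6-methoxyphenyl]-3-[3-(benzyloxy)-2,4-dimethoxyphenyl]chromane | COc1ccc([C@@H]2COc3cc(OCc4ccccc4)ccc3[C@H]2c2c(OC)cc(OCc3ccccc3)cc2C(=C)COc2cc(OCc3ccccc3)ccc2C=C)c(OC)c1OCc1ccccc1
F4 | step 16 | (3R,4S)-7-(benzyloxy)-4-{4-(benzyloxy)-2-[7-(benzyloxy)-2H-chromen-3-yl]-6-methoxyphenyl}-3-[3-(benzyloxy)-2,4-dimethoxyphenyl]chromane | COc1ccc([C@@H]2COc3cc(OCc4ccccc4)ccc3[C@H]2c2c(OC)cc(OCc3ccccc3)cc2C2=Cc3ccc(OCc4ccccc4)cc3OC2)c(OC)c1OCc1ccccc1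
F5 | step 10 | racemic 3,4-trans-7-(benzyloxy)-4-[4-(benzyloxy)-2-bromo-6-methoxyphenyl]-3-[3-(benzyloxy)-2,4-dimethoxyphenyl]-2-methoxychromane | COc1ccc(C2C(OC)Oc3cc(OCc4ccccc4)ccc3C2c2c(OC)cc(OCc3ccccc3)cc2Br)c(OC)c1OCc1ccccc1
F6 | step 10 | racemic 3,4-trans-7-(benzyloxy)-4-[4-(benzyloxy)-2-bromo-6-methoxyphenyl]-3-[3-(benzyloxy)-2,4-dimethoxyphenyl]chromane | COc1ccc(C2COc3cc(OCc4ccccc4)ccc3C2c2c(OC)cc(OCc3ccccc3)cc2Br)c(OC)c1OCc1ccccc1
F7 | step 17 | (2R)-2-{5-(benzyloxy)-2-[(3R,4S)-7-(benzyloxy)-3-[3-(benzyloxy)-2,4-dimethoxyphenyl]chroman-4-yl]-3-methoxyphenyl}-3-[4-(benzyloxy)-2-hydroxyphenyl]propan-1-ol | COc1ccc([C@@H]2COc3cc(OCc4ccccc4)ccc3[C@H]2c2c(OC)cc(OCc3ccccc3)cc2[C@H](CO)Cc2ccc(OCc3ccccc3)cc2O)c(OC)c1OCc1ccccc1
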